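**Remark on the chemistry.** The 2-pyranone unit (ring D below) is handled as its acidic 4-hydroxy tautomer. Enol silane 2 is used as obtained (expected mainly Z), because its geometry is lost when ring D forms. Flavanone numbering (O1, C2 … C8a) is used for rings A and C; ring B is the phenyl group.

**Retrosynthetic overview**

1. The target is taken back to its 5,7-di-O-methyl ether without the C8 acyl group; the last two steps are C8 acylation with 3-methylbut-2-enoyl chloride and BCl3 cleavage of the two carbonyl-flanked methyl ethers.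
2. Key disconnection C4–C4a of ring C: intramolecular Friedel–Crafts acylation of an (S)-3-aryloxy-3-phenylpropanoic acid. It rests on the fact that in ring A the carbon carrying the ring oxygen (C8a with O1) is para to the bridge-bearing carbon C6. The aryl ether of a 4-substituted 3,5-dimethoxyphenol therefore has two equivalent ortho carbons, and acylation at either gives C4–C4a with the CH2 bridge at C6 and C8 as the single free carbon.
3. The acid comes from a reductive Knoevenagel union (CH2 bridge between C6 and C3 of ring D) of the pyranone with a 4-aryloxy-2,6-dimethoxybenzaldehyde. Its O1–C2 bond is made by Mitsunobu inversion of ethyl (R)-3-hydroxy-3-phenylpropanoate, which sets C2 as S.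
4. Ring D is made from the enol silane of pentan-3-one and malonyl dichloride.
5. Order of ring formation: ring D (step 2), then ring C (step 6); rings A and B are bought.

Key step: step 6

**Route**

Step 1
Reactants: 1 pentan-3-one
Product: 2 (Z)-3-(trimethylsilyloxy)pent-2-ene
Conditions: TMSOTf (1.1 equiv), Et3N (1.5 equiv), CH2Cl2, 0 °C
Reagents that add atoms: trimethylsilyl trifluoromethanesulfonate, C[Si](C)(C)OS(=O)(=O)C(F)(F)F
Why: Soft enolisation and O-silylation of a symmetrical ketone with a silyl triflate and an amine base (standard silyl enol ether synthesis), in which only one regioisomer can form.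

Step 2
Reactants: 2 (Z)-3-(trimethylsilyloxy)pent-2-ene; 3 malonyl dichloride
Product: 5 6-ethyl-4-hydroxy-5-methyl-2H-pyran-2-one, via diketo acid chloride 4 (not isolated)
Conditions: Et2O, −78 °C → rt
Reagents that add atoms: none
Why: C-acylation of the enol silane by one acyl chloride group gives 4, whose distal enol oxygen closes onto the second acyl chloride (lactonisation), the established 4-hydroxy-2-pyranone synthesis from silyl enol ethers and malonyl dichloride.

Step 3
Reactants: 6 4-hydroxy-2,6-dimethoxybenzaldehyde; 7 ethyl (R)-3-hydroxy-3-phenylpropanoate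
Product: 8 ethyl (S)-3-(4-formyl-3,5-dimethoxyphenoxy)-3-phenylpropanoate
Conditions: PPh3, DIAD, THF, 0 °C → rt (DIAD added last)
Reagents that add atoms: none
Why: Mitsunobu etherification in which the acidic para-formyl phenol displaces the oxyphosphonium derivative of the benzylic alcohol by SN2 with inversion, so the (R)-carbinol becomes the (S)-aryl ether carbon (later C2); the acidity of 6 and the low temperature should favour substitution over elimination to ethyl cinnamate.

Step 4
Reactants: 8 ethyl (S)-3-(4-formyl-3,5-dimethoxyphenoxy)-3-phenylpropanoate; 5 6-ethyl-4-hydroxy-5-methyl-2H-pyran-2-one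
Product: 10 ethyl (S)-3-{4-[(6-ethyl-4-hydroxy-5-methyl-2-oxo-2H-pyran-3-yl)methyl]-3,5-dimethoxyphenoxy}-3-phenylpropanoate, via alkylidene pyrandione 9 (not isolated)
Conditions: Hantzsch ester (diethyl 2,6-dimethyl-1,4-dihydropyridine-3,5-dicarboxylate, 1.1 equiv), L-proline (20 mol%), CH2Cl2, rt
Reagents that add atoms: none
Why: Three-component reductive Knoevenagel alkylation, in which proline-catalysed condensation at C3 of the pyranone (its only free nucleophilic carbon) gives the electrophilic alkylidene 9, which should take a hydride from the Hantzsch ester faster than it adds a second pyranone, under neutral conditions that leave the β-aryloxy ester untouched.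

Step 5
Reactants: 10 ethyl (S)-3-{4-[(6-ethyl-4-hydroxy-5-methyl-2-oxo-2H-pyran-3-yl)methyl]-3,5-dimethoxyphenoxy}-3-phenylpropanoate
Product: 11 (S)-3-{4-[(6-ethyl-4-hydroxy-5-methyl-2-oxo-2H-pyran-3-yl)methyl]-3,5-dimethoxyphenoxy}-3-phenylpropanoic acid
Conditions: LiOH·H2O (3 equiv), THF/H2O, 0 °C; then 1 M HCl to pH 3
Reagents that add atoms: lithium hydroxide, [Li+].[OH-]
Why: Ester saponification by hydroxide attack at the acyl carbon, which at 0 °C should be much faster than α-deprotonation, so β-elimination of the electron-rich aryloxide is not expected, the stereocentre (no acidic hydrogen on it) is retained and ring D is shielded as its enolate salt.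

Step 6
Reactants: 11 (S)-3-{4-[(6-ethyl-4-hydroxy-5-methyl-2-oxo-2H-pyran-3-yl)methyl]-3,5-dimethoxyphenoxy}-3-phenylpropanoic acid
Product: 14 (S)-6-[(6-ethyl-4-hydroxy-5-methyl-2-oxo-2H-pyran-3-yl)methyl]-5,7-dimethoxy-2-phenylchroman-4-one, via mixed trifluoroacetic anhydride 12 (not isolated), via chromanone enol trifluoroacetate 13 (not isolated)
Conditions: TFAA (2.5 equiv), CH2Cl2 (0.02 M), 0 °C → rt; then aq. NaHCO3, re-acidify to pH 4
Reagents that add atoms: none
Why: Intramolecular Friedel–Crafts acylation: TFAA turns the acid into the mixed carboxylic trifluoroacetic anhydride 12 (the acidic ring D hydroxyl is trifluoroacetylated at the same time, which masks it), the activated acyl carbon is attacked by the ring carbon ortho to the ether oxygen and para to a methoxy group, and proton loss from the arenium ion gives the aryl ketone, forming C4–C4a. The closest known reaction type is the anhydride- or acid-mediated cyclisation of 3-aryloxypropanoic acids to chroman-4-ones. Ring C closes as a six-membered ring by electrophilic aromatic substitution (6-exo attack on the acyl carbon, with the arene carbon as nucleophile). No stereocentre is created; C2, set in step 3, carries no acidic hydrogen and none of its bonds is broken. The step needs regioselectivity on ring A, which the substrate secures by symmetry, since O1 is para to the bridge carbon and both open ortho carbons are equivalent, each giving the 6-substituted 5,7-dimethoxy pattern with C8 left free. It also needs chemoselectivity against ionisation of the benzylic C2–O bond and acid opening of the new β-aryloxy ketone, which the absence of any strong Lewis or Brønsted acid and the high nucleophilicity of the trialkoxy ring at 0 °C should secure; the enol trifluoroacetate 13 is hydrolysed in the bicarbonate work-up.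

Step 7
Reactants: 14 (S)-6-[(6-ethyl-4-hydroxy-5-methyl-2-oxo-2H-pyran-3-yl)methyl]-5,7-dimethoxy-2-phenylchroman-4-one; 15 3-methylbut-2-enoyl chloride
Product: 17 (S)-6-[(6-ethyl-4-hydroxy-5-methyl-2-oxo-2H-pyran-3-yl)methyl]-5,7-dimethoxy-8-(3-methylbut-2-enoyl)-2-phenylchroman-4-one, via bis-acylated enol ester 16 (not isolated)
Conditions: 15 (2.5 equiv), TiCl4 (4 equiv), CH2Cl2, −20 → 0 °C; aqueous work-up; then MeOH, DMAP (0.2 equiv), rt
Reagents that add atoms: none
Why: Friedel–Crafts acylation at C8, the only unsubstituted carbon of ring A (ortho to O1 and to the 7-methoxy group, para to the 5-methoxy group, meta to the C4 carbonyl); the acidic ring D hydroxyl is acylated as well (16), and this activated enol ester should be cleaved selectively by DMAP-catalysed methanolysis under conditions too mild to open ring C.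

Step 8
Reactants: 17 (S)-6-[(6-ethyl-4-hydroxy-5-methyl-2-oxo-2H-pyran-3-yl)methyl]-5,7-dimethoxy-8-(3-methylbut-2-enoyl)-2-phenylchroman-4-one
Product: 19 (S)-6-[(6-ethyl-4-hydroxy-5-methyl-2-oxo-2H-pyran-3-yl)methyl]-5,7-dihydroxy-8-(3-methylbut-2-enoyl)-2-phenylchroman-4-one, via tris(dichloroboryl) derivative 18 (not isolated)
Conditions: BCl3 (6 equiv), CH2Cl2, −78 → 0 °C; then ice-water
Reagents that add atoms: none
Why: Chelation-assisted aryl methyl ether cleavage, in which BCl3 held between a carbonyl oxygen and the neighbouring methoxy oxygen (C4=O with 5-OMe, the C8 acyl C=O with 7-OMe) lets chloride remove each methyl group as chloromethane at or below 0 °C and hydrolysis of the boron aryloxides 18 releases the target, without base, so the enone, the free 7-hydroxyl and C2 should stay as they are.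

**Compound list**

1 | pentan-3-one | CCC(=O)CC | starting material
2 | (Z)-3-(trimethylsilyloxy)pent-2-ene | C/C=C(\O[Si](C)(C)C)CC | intermediate
3 | malonyl dichloride | ClC(=O)CC(=O)Cl | starting material
4 | 4-methyl-3,5-dioxoheptanoyl chloride | CCC(=O)C(C)C(=O)CC(=O)Cl | intermediate (not isolated)
5 | 6-ethyl-4-hydroxy-5-methyl-2H-pyran-2-one | CCc1oc(=O)cc(O)c1C | intermediate
6 | 4-hydroxy-2,6-dimethoxybenzaldehyde | COc1cc(O)cc(OC)c1C=O | starting material
7 | ethyl (R)-3-hydroxy-3-phenylpropanoate | CCOC(=O)C[C@H](c1ccccc1)O | starting material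
8 | ethyl (S)-3-(4-formyl-3,5-dimethoxyphenoxy)-3-phenylpropanoate | CCOC(=O)C[C@@H](c1ccccc1)Oc1cc(OC)c(C=O)c(OC)c1 | intermediate
9 | ethyl (S)-3-{4-[(6-ethyl-5-methyl-2,4-dioxo-2H-pyran-3(4H)-ylidene)methyl]-3,5-dimethoxyphenoxy}-3-phenylpropanoate | CCOC(=O)C[C@@H](c1ccccc1)Oc1cc(OC)c(C=C2C(=O)OC(CC)=C(C)C2=O)c(OC)c1 | intermediate (not isolated)
10 | ethyl (S)-3-{4-[(6-ethyl-4-hydroxy-5-methyl-2-oxo-2H-pyran-3-yl)methyl]-3,5-dimethoxyphenoxy}-3-phenylpropanoate | CCOC(=O)C[C@@H](c1ccccc1)Oc1cc(OC)c(Cc2c(O)c(C)c(CC)oc2=O)c(OC)c1 | intermediate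
11 | (S)-3-{4-[(6-ethyl-4-hydroxy-5-methyl-2-oxo-2H-pyran-3-yl)methyl]-3,5-dimethoxyphenoxy}-3-phenylpropanoic acid | OC(=O)C[C@@H](c1ccccc1)Oc1cc(OC)c(Cc2c(O)c(C)c(CC)oc2=O)c(OC)c1 | intermediate (key-step precursor)
12 | mixed anhydride of 11 with trifluoroacetic acid, ring D hydroxyl as trifluoroacetate | O=C(OC(=O)C(F)(F)F)C[C@@H](c1ccccc1)Oc1cc(OC)c(Cc2c(OC(=O)C(F)(F)F)c(C)c(CC)oc2=O)c(OC)c1 | intermediate (not isolated)
13 | 6-ethyl-3-{[(S)-5,7-dimethoxy-4-oxo-2-phenylchroman-6-yl]methyl}-5-methyl-2-oxo-2H-pyran-4-yl trifluoroacetate | O=C1C[C@@H](c2ccccc2)Oc2cc(OC)c(Cc3c(OC(=O)C(F)(F)F)c(C)c(CC)oc3=O)c(OC)c12 | intermediate (not isolated)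
14 | (S)-6-[(6-ethyl-4-hydroxy-5-methyl-2-oxo-2H-pyran-3-yl)methyl]-5,7-dimethoxy-2-phenylchroman-4-one | O=C1C[C@@H](c2ccccc2)Oc2cc(OC)c(Cc3c(O)c(C)c(CC)oc3=O)c(OC)c12 | intermediate (key-step product)
15 | 3-methylbut-2-enoyl chloride | CC(C)=CC(=O)Cl | starting material
16 | 6-ethyl-3-{[(S)-5,7-dimethoxy-8-(3-methylbut-2-enoyl)-4-oxo-2-phenylchroman-6-yl]methyl}-5-methyl-2-oxo-2H-pyran-4-yl 3-methylbut-2-enoate | O=C1C[C@@H](c2ccccc2)Oc2c(C(=O)C=C(C)C)c(OC)c(Cc3c(OC(=O)C=C(C)C)c(C)c(CC)oc3=O)c(OC)c12 | intermediate (not isolated)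
17 | (S)-6-[(6-ethyl-4-hydroxy-5-methyl-2-oxo-2H-pyran-3-yl)methyl]-5,7-dimethoxy-8-(3-methylbut-2-enoyl)-2-phenylchroman-4-one | O=C1C[C@@H](c2ccccc2)Oc2c(C(=O)C=C(C)C)c(OC)c(Cc3c(O)c(C)c(CC)oc3=O)c(OC)c12 | intermediate
18 | tris(dichloroboryl) derivative of the target (5-O, 7-O and ring D 4-O each carrying BCl2) | O=C1C[C@@H](c2ccccc2)Oc2c(C(=O)C=C(C)C)c(OB(Cl)Cl)c(Cc3c(OB(Cl)Cl)c(C)c(CC)oc3=O)c(OB(Cl)Cl)c12 | intermediate (not isolated)
19 | (S)-6-[(6-ethyl-4-hydroxy-5-methyl-2-oxo-2H-pyran-3-yl)methyl]-5,7-dihydroxy-8-(3-methylbut-2-enoyl)-2-phenylchroman-4-one | CCc1oc(=O)c(Cc2c(O)c(C(=O)C=C(C)C)c3c(c2O)C(=O)C[C@@H](c2ccccc2)O3)c(O)c1C | target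

**Step count**

Total: 8 steps. Longest linear sequence: 7 steps (steps 1, 2, 4, 5, 6, 7, 8, from pentan-3-one); from aldehyde 6 the sequence is 6 steps.

**Steps most likely to fail**

Step 7. The intermolecular acylation may be too slow at a carbon flanked on both sides and sitting on a ring already deactivated by the C4 carbonyl. Long exposure to TiCl4 could then open ring C by Lewis-acid-induced retro-oxa-Michael reaction (loss of the C2 configuration through the chalcone), remove the 5-methyl group early, or add HCl to the enone. The fallback builds the acyl group in stages with a smaller, more reactive electrophile. It sets out from 14: Rieche formylation (dichloromethyl methyl ether, TiCl4, CH2Cl2, −20 °C) should give (S)-6-[(6-ethyl-4-hydroxy-5-methyl-2-oxo-2H-pyran-3-yl)methyl]-5,7-dimethoxy-4-oxo-2-phenylchromane-8-carbaldehyde F1. 2-Methylprop-1-enylmagnesium bromide (2.2 equiv, THF, −78 °C; the first equivalent is consumed by the ring D hydroxyl) should add to the aldehyde in preference to the hindered, electron-rich C4 ketone, giving the 8-(1-hydroxy-3-methylbut-2-enyl) compound F2 as a mixture of carbinol epimers. Oxidation of this benzylic-allylic alcohol with MnO2 (CH2Cl2, rt) brings the fallback back to the route at 17.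

Step 8. Besides the two methyl ethers, BCl3 held between the C8 carbonyl and O1 may cleave the benzylic O1–C2 bond, opening ring C and scrambling C2. The second demethylation (7-OMe) may also stall, and HCl or the freed 7-hydroxyl may add to the enone (closure to a 2,2-dimethylchromanone). The fallback reverses the order of events. It sets out from 14: both methyl ethers are removed with BBr3 (CH2Cl2, −78 → 0 °C) while neither an enone nor a carbonyl next to O1 is present, to give (S)-6-[(6-ethyl-4-hydroxy-5-methyl-2-oxo-2H-pyran-3-yl)methyl]-5,7-dihydroxy-2-phenylchroman-4-one F3. Direct C-acylation of this phloroglucinol-type ring with 15 (1.1 equiv) and TiCl4 (CH2Cl2, −20 °C) at C8, the only open position of ring A, then comes back to the route at 19.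

Step 3. The activated β-hydroxy ester may undergo β-elimination to ethyl cinnamate in competition with substitution, and partial ionisation at the benzylic carbon may lower the enantiomeric purity at C2. The fallback removes the acidic α-hydrogens by carrying the carboxyl carbon as a protected primary alcohol. It sets out from 6. Commercial (R)-1-phenylpropane-1,3-diol is silylated at its primary hydroxyl (TBSCl, imidazole, CH2Cl2, 0 °C) to (R)-3-[(tert-butyldimethylsilyl)oxy]-1-phenylpropan-1-ol F4. Mitsunobu coupling of F4 with 6 (PPh3, DIAD, THF, 0 °C, inversion) should give (S)-4-{3-[(tert-butyldimethylsilyl)oxy]-1-phenylpropoxy}-2,6-dimethoxybenzaldehyde F5. TBAF (THF, 0 °C) frees (S)-4-(3-hydroxy-1-phenylpropoxy)-2,6-dimethoxybenzaldehyde F6. TEMPO (cat.) with PhI(OAc)2 in MeCN/H2O oxidises the primary alcohol, but not the electron-rich aryl aldehyde, to (S)-3-(4-formyl-3,5-dimethoxyphenoxy)-3-phenylpropanoic acid F7. Reductive Knoevenagel alkylation of F7 with 5 (Hantzsch ester, L-proline, CH2Cl2, rt) then comes back to the route at acid 11, so that steps 4 and 5 on the ester are bypassed.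

**Further compounds**

F1 | step 7 | (S)-6-[(6-ethyl-4-hydroxy-5-methyl-2-oxo-2H-pyran-3-yl)methyl]-5,7-dimethoxy-4-oxo-2-phenylchromane-8-carbaldehyde | O=C1C[C@@H](c2ccccc2)Oc2c(C=O)c(OC)c(Cc3c(O)c(C)c(CC)oc3=O)c(OC)c12
F2 | step 7 | (2S)-6-[(6-ethyl-4-hydroxy-5-methyl-2-oxo-2H-pyran-3-yl)methyl]-8-(1-hydroxy-3-methylbut-2-en-1-yl)-5,7-dimethoxy-2-phenylchroman-4-one (carbinol epimers) | O=C1C[C@@H](c2ccccc2)Oc2c(C(O)C=C(C)C)c(OC)c(Cc3c(O)c(C)c(CC)oc3=O)c(OC)c12
F3 | step 8 | (S)-6-[(6-ethyl-4-hydroxy-5-methyl-2-oxo-2H-pyran-3-yl)methyl]-5,7-dihydroxy-2-phenylchroman-4-one | O=C1C[C@@H](c2ccccc2)Oc2cc(O)c(Cc3c(O)c(C)c(CC)oc3=O)c(O)c12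
F4 | step 3 | (R)-3-[(tert-butyldimethylsilyl)oxy]-1-phenylpropan-1-ol | CC(C)(C)[Si](C)(C)OCC[C@H](c1ccccc1)O
F5 | step 3 | (S)-4-{3-[(tert-butyldimethylsilyl)oxy]-1-phenylpropoxy}-2,6-dimethoxybenzaldehyde | CC(C)(C)[Si](C)(C)OCC[C@@H](c1ccccc1)Oc1cc(OC)c(C=O)c(OC)c1
F6 | step 3 | (S)-4-(3-hydroxy-1-phenylpropoxy)-2,6-dimethoxybenzaldehyde | OCC[C@@H](c1ccccc1)Oc1cc(OC)c(C=O)c(OC)c1
F7 | step 3 | (S)-3-(4-formyl-3,5-dimethoxyphenoxy)-3-phenylpropanoic acid | OC(=O)C[C@@H](c1ccccc1)Oc1cc(OC)c(C=O)c(OC)c1
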